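**Retrosynthetic overview**

1. Pterocarpan numbering is used: ring A (C1–C4, C4a, C11b), ring B (O5, C6, C6a), ring C (O11, C11a), ring D (C6b–C10a, 9-OMe), ring E (dimethyldihydropyran on C1–C2, oxygen on C1). The target is the cis (6aS,11aS) isomer.
2. Feature used: C6a and C11a are adjacent carbons that join ring D (at C6b) to ring A (at C11b), ring D bears O11 ortho to C6b, and C6 is a single carbon on C6a. C6a–C11a can therefore be a diarylalkyne, O11 its internal nucleophile, and C6 can come from carbon monoxide.
3. Backwards: O–Si cleavage; the C6a–H and C11a–H bonds by enantioselective cis-hydrogenation of the pterocarpene; O5–C6 of ring B by Mitsunobu closure after reduction of a coumestan lactone; O11–C11a and C6a–C6 by oxypalladation and carbonylation of an ortho-alkynylphenol.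
4. The alkyne comes from Sonogashira coupling (C6a–C6b) with 2-iodo-5-methoxyphenyl acetate and Ohira–Bestmann homologation of the ring A/E chromane-8-carbaldehyde. Ring E comes from C-prenylation and acid cyclisation of 2,4,6-trihydroxybenzaldehyde with O4 blocked.
5. Ring order: A and D are bought; E is built first, then C (key step), then the lactone ring, which is reopened and reclosed as ring B.

Key step: step 9

Remark: the sense of induction of the chiral carbene ligand on this ring system cannot be predicted; the (R,R) ligand is written, and its antipode is to be used if the (R,R) ligand turns out to give the (6aR,11aR) product.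

**Route**

Step 1
Reactants: 1 2,4,6-trihydroxybenzaldehyde
Product: 2 2,6-dihydroxy-4-[(triisopropylsilyl)oxy]benzaldehyde
Conditions: TIPSCl (1.05 equiv), imidazole, DMF, 0 °C
Reagents that add atoms: triisopropylsilyl chloride, CC(C)[Si](Cl)(C(C)C)C(C)C
Why: Regioselective O-silylation: the 4-OH is the most acidic hydroxyl and the only one not flanking the formyl group, and the bulky silyl chloride should not reach the hydrogen-bonded 2- and 6-OH, so O4 alone is blocked.

Step 2
Reactants: 2 2,6-dihydroxy-4-[(triisopropylsilyl)oxy]benzaldehyde, 3 prenyl bromide (1-bromo-3-methylbut-2-ene)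
Product: 4 2,6-dihydroxy-3-(3-methylbut-2-en-1-yl)-4-[(triisopropylsilyl)oxy]benzaldehyde
Conditions: DBU (1.1 equiv), THF, 0 °C to rt
Reagents that add atoms: none
Why: C-Prenylation of an acylphloroglucinol-type phenoxide (Friedel–Crafts-type C-alkylation under amidine base in a weakly polar solvent): with O4 silylated the ambident anion should react at the ring carbon ortho/para to the chelated phenoxide, and C3 and C5 are equivalent, so one mono-C-prenyl product is expected after removal of O-prenyl and bis-prenyl material.

Step 3
Reactants: 4 2,6-dihydroxy-3-(3-methylbut-2-en-1-yl)-4-[(triisopropylsilyl)oxy]benzaldehyde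
Product: 5 7-hydroxy-2,2-dimethyl-5-[(triisopropylsilyl)oxy]chromane-8-carbaldehyde
Conditions: TsOH·H2O (10 mol%), toluene, 80 °C
Reagents that add atoms: none
Why: Acid-catalysed intramolecular hydroalkoxylation (Markovnikov addition through the tertiary cation, six-membered closure) of the prenyl alkene by the neighbouring 2-OH builds ring E, and closure onto O4 is excluded by the silyl ether, which places the formyl group at C8 of the chromane.

Step 4
Reactants: 5 7-hydroxy-2,2-dimethyl-5-[(triisopropylsilyl)oxy]chromane-8-carbaldehyde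
Product: 8 5,7-bis(benzyloxy)-2,2-dimethylchromane-8-carbaldehyde, via dihydroxy aldehyde 6 (not isolated), via mono-benzyl ether 7 (not isolated)
Conditions: CsF, BnBr (2.5 equiv), DMF, rt; then K2CO3, 60 °C
Reagents that add atoms: benzyl bromide, BrCc1ccccc1
Why: Fluoride-induced desilylation with Williamson benzylation in the same flask, then carbonate-mediated benzylation of the chelated 7-OH; the exchange is made here because an aryl silyl ether, above all one para to a formyl group, would not reliably survive the carbonate/methanol media of steps 5, 8 and 9, whereas benzyl ethers do, and the O7 benzyl ether keeps this oxygen from attacking the alkyne in step 9.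

Step 5
Reactants: 8 5,7-bis(benzyloxy)-2,2-dimethylchromane-8-carbaldehyde
Product: 9 5,7-bis(benzyloxy)-8-ethynyl-2,2-dimethylchromane
Conditions: dimethyl (1-diazo-2-oxopropyl)phosphonate, K2CO3, MeOH–THF, rt
Reagents that add atoms: dimethyl (1-diazo-2-oxopropyl)phosphonate, COP(=O)(OC)C(=[N+]=[N-])C(C)=O
Why: Ohira–Bestmann (Seyferth–Gilbert) homologation: the diazomethylphosphonate anion formed in methanol adds to the non-enolisable aldehyde, and loss of phosphate and N2 followed by a 1,2-hydrogen shift should give the terminal alkyne, whose new carbon becomes C6a.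

Step 6
Reactants: 10 2-iodo-5-methoxyphenol
Product: 11 2-iodo-5-methoxyphenyl acetate
Conditions: Ac2O, pyridine, CH2Cl2, 0 °C to rt
Reagents that add atoms: acetic anhydride, CC(=O)OC(C)=O
Why: O-Acetylation (nucleophilic acyl substitution) masks the phenol so that the coupling in step 7 stops at the alkyne instead of cyclising to a 3-unsubstituted benzofuran.

Step 7
Reactants: 9 5,7-bis(benzyloxy)-8-ethynyl-2,2-dimethylchromane, 11 2-iodo-5-methoxyphenyl acetate
Product: 12 2-{[5,7-bis(benzyloxy)-2,2-dimethylchroman-8-yl]ethynyl}-5-methoxyphenyl acetate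
Conditions: Pd(PPh3)2Cl2 (3 mol%), CuI (5 mol%), Et3N, THF, degassed, rt to 40 °C
Reagents that add atoms: none
Why: Sonogashira coupling: oxidative addition of the aryl iodide to zerovalent palladium, transmetalation of the copper acetylide and reductive elimination form the C6a–C6b bond under conditions where the aryl acetate and the benzyl ethers are inert.

Step 8
Reactants: 12 2-{[5,7-bis(benzyloxy)-2,2-dimethylchroman-8-yl]ethynyl}-5-methoxyphenyl acetate
Product: 13 2-{[5,7-bis(benzyloxy)-2,2-dimethylchroman-8-yl]ethynyl}-5-methoxyphenol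
Conditions: K2CO3 (0.2 equiv), MeOH–THF, 0 °C
Reagents that add atoms: none
Why: Base-catalysed transesterification (methanolysis) of the aryl acetate, far faster than any reaction of the benzyl ethers or the alkyne at 0 °C, frees the ring D phenol that is the nucleophile of the key step.

Step 9
Reactants: 13 2-{[5,7-bis(benzyloxy)-2,2-dimethylchroman-8-yl]ethynyl}-5-methoxyphenol
Product: 14 methyl 2-[5,7-bis(benzyloxy)-2,2-dimethylchroman-8-yl]-6-methoxy-1-benzofuran-3-carboxylate
Conditions: PdI2 (5 mol%), thiourea (5 mol%), CBr4, Cs2CO3, CO (1 atm), MeOH, 40 °C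
Reagents that add atoms: carbon monoxide, [C-]#[O+]; methanol, CO
Why: Divalent palladium (PdI2–thiourea) coordinates the alkyne of the caesium phenoxide of 13 and the ring D oxygen adds anti across it in a 5-endo-dig oxypalladation, which closes ring C (O11–C11a) and leaves a benzofuran-3-yl–palladium bond at C6a. CO inserts into this bond to give the acylpalladium (C6a–C6), methanolysis releases ester 14 and zerovalent palladium, and CBr4 returns the metal to divalent palladium. The closest known reaction type is the PdI2–thiourea/CBr4 carbonylative annulation of ortho-hydroxyaryl alkynes to 2-substituted benzofuran-3-carboxylates, which tolerates ortho-alkoxy groups on the second aryl ring. No stereocentre is formed. The step needs attack by the ring D oxygen and not by a ring A oxygen, and carbonylation faster than protonolysis of the C6a–Pd bond; the first is secured because both oxygens flanking the alkyne on ring A (O5 and the ring E oxygen) are etherified, the second by the CO atmosphere and the carbonate base, which keeps the medium free of acid.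

Step 10
Reactants: 14 methyl 2-[5,7-bis(benzyloxy)-2,2-dimethylchroman-8-yl]-6-methoxy-1-benzofuran-3-carboxylate
Product: 16 3-hydroxy-9-methoxycoumestan (6H-benzofuro[3,2-c]chromen-6-one) carrying ring E (2,2-dimethyl-3,4-dihydro-2H-pyran fused at C1 through oxygen and at C2 through CH2), via dihydroxy ester 15 (not isolated)
Conditions: H2 (1 atm), Pd/C (10% palladium on carbon), EtOAc–MeOH, rt; then TsOH·H2O (cat.), toluene, 80 °C
Reagents that add atoms: none
Why: Hydrogenolysis of both benzyl ethers frees O5–H next to the C6 ester, and acid-catalysed transesterification (lactonisation to a six-membered ring) should close the coumestan lactone; the tetrasubstituted, ester-conjugated benzofuran bond is not expected to be reduced over Pd/C at 1 atm.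

Step 11
Reactants: 16 3-hydroxy-9-methoxycoumestan carrying ring E
Product: 17 9-methoxy-3-[(triisopropylsilyl)oxy]coumestan carrying ring E
Conditions: TIPSCl, imidazole, DMF, rt
Reagents that add atoms: triisopropylsilyl chloride, CC(C)[Si](Cl)(C(C)C)C(C)C
Why: Silylation of the single remaining phenol (C3–OH): no basic methanol follows, so the silyl ether is now safe, it leaves O5–H as the only phenol for step 13, and it should make the later intermediates soluble in hexane for step 14.

Step 12
Reactants: 17 9-methoxy-3-[(triisopropylsilyl)oxy]coumestan carrying ring E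
Product: 18 {2-[7-hydroxy-2,2-dimethyl-5-(triisopropylsilyloxy)chroman-8-yl]-6-methoxy-1-benzofuran-3-yl}methanol
Conditions: LiAlH4, THF, −10 to 0 °C
Reagents that add atoms: none
Why: Hydride reduction of the aryl lactone (ester to primary alcohol with release of the O5 phenoxide); the hindered aryl triisopropylsilyl ether and the benzofuran should not be attacked at 0 °C.

Step 13
Reactants: 18 {2-[7-hydroxy-2,2-dimethyl-5-(triisopropylsilyloxy)chroman-8-yl]-6-methoxy-1-benzofuran-3-yl}methanol
Product: 19 9-methoxy-3-[(triisopropylsilyl)oxy]-6H-benzofuro[3,2-c]chromene (pterocarp-6a(11a)-ene) carrying ring E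
Conditions: PPh3, DIAD, THF, 0 °C to rt
Reagents that add atoms: none
Why: Intramolecular Mitsunobu etherification: the primary benzofuran-3-ylmethanol is activated as its alkoxyphosphonium ion and displaced by the O5 phenoxide in a 6-exo-tet closure of ring B, under neutral conditions that avoid acid-promoted ionisation of the electron-rich benzylic alcohol.

Step 14
Reactants: 19 9-methoxy-3-[(triisopropylsilyl)oxy]-6H-benzofuro[3,2-c]chromene carrying ring E
Product: 20 (6aS,11aS)-9-methoxy-3-[(triisopropylsilyl)oxy]-6a,11a-dihydro-6H-benzofuro[3,2-c]chromene (cis-pterocarpan) carrying ring E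
Conditions: Ru(cod)(2-methylallyl)2 (5 mol%), 1,3-bis[(1R)-1-(naphthalen-1-yl)ethyl]-4,5-dihydroimidazolium tetrafluoroborate (10 mol%), KOtBu, n-hexane, 70 °C; then 19, H2 (80 bar), 40 °C
Reagents that add atoms: none
Why: Proposed new method: ruthenium complexes of this chiral N-heterocyclic carbene are known to hydrogenate the furan ring of 2-substituted benzofurans enantioselectively by syn delivery of two hydrogens to one face of C2=C3 (closest known reaction type: enantioselective hydrogenation of 2-aryl- and 2-alkylbenzofurans to 2,3-dihydrobenzofurans), and the same syn addition to the tetrasubstituted, ring-fused C6a=C11a bond of 19, not yet shown for a 2,3-disubstituted benzofuran, would set both stereocentres at once, cis by mechanism, with the face chosen by the chiral pocket of the carbene so that (6aS,11aS) results.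

Step 15
Reactants: 20 (6aS,11aS)-9-methoxy-3-[(triisopropylsilyl)oxy]pterocarpan carrying ring E
Product: 21 (6aS,11aS)-3-hydroxy-9-methoxypterocarpan carrying ring E (CNP0207547.1)
Conditions: Bu4NF, AcOH, THF, 0 °C
Reagents that add atoms: none
Why: Fluoride-mediated desilylation (Si–F bond formation) under acetic acid buffering frees the C3 phenol without acid or strong base, so the acid-labile C11a–O11 benzylic ether and both stereocentres should stay untouched.

**Compound list**

1 | 2,4,6-trihydroxybenzaldehyde | O=Cc1c(O)cc(O)cc1O | starting material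
2 | 2,6-dihydroxy-4-[(triisopropylsilyl)oxy]benzaldehyde | O=Cc1c(O)cc(O[Si](C(C)C)(C(C)C)C(C)C)cc1O | intermediate
3 | prenyl bromide (1-bromo-3-methylbut-2-ene) | CC(C)=CCBr | starting material
4 | 2,6-dihydroxy-3-(3-methylbut-2-en-1-yl)-4-[(triisopropylsilyl)oxy]benzaldehyde | O=Cc1c(O)cc(O[Si](C(C)C)(C(C)C)C(C)C)c(CC=C(C)C)c1O | intermediate
5 | 7-hydroxy-2,2-dimethyl-5-[(triisopropylsilyl)oxy]chromane-8-carbaldehyde | O=Cc1c(O)cc(O[Si](C(C)C)(C(C)C)C(C)C)c2CCC(C)(C)Oc12 | intermediate
6 | 5,7-dihydroxy-2,2-dimethylchromane-8-carbaldehyde (present as its caesium 5-phenoxide) | O=Cc1c(O)cc(O)c2CCC(C)(C)Oc12 | intermediate (not isolated)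
7 | 5-(benzyloxy)-7-hydroxy-2,2-dimethylchromane-8-carbaldehyde | O=Cc1c(O)cc(OCc2ccccc2)c2CCC(C)(C)Oc12 | intermediate (not isolated)
8 | 5,7-bis(benzyloxy)-2,2-dimethylchromane-8-carbaldehyde | O=Cc1c(OCc2ccccc2)cc(OCc2ccccc2)c2CCC(C)(C)Oc12 | intermediate
9 | 5,7-bis(benzyloxy)-8-ethynyl-2,2-dimethylchromane | C#Cc1c(OCc2ccccc2)cc(OCc2ccccc2)c2CCC(C)(C)Oc12 | intermediate
10 | 2-iodo-5-methoxyphenol | COc1ccc(I)c(O)c1 | starting material
11 | 2-iodo-5-methoxyphenyl acetate | COc1ccc(I)c(OC(C)=O)c1 | intermediate
12 | 2-{[5,7-bis(benzyloxy)-2,2-dimethylchroman-8-yl]ethynyl}-5-methoxyphenyl acetate | COc1ccc(C#Cc2c(OCc3ccccc3)cc(OCc3ccccc3)c3CCC(C)(C)Oc23)c(OC(C)=O)c1 | intermediate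
13 | 2-{[5,7-bis(benzyloxy)-2,2-dimethylchroman-8-yl]ethynyl}-5-methoxyphenol | COc1ccc(C#Cc2c(OCc3ccccc3)cc(OCc3ccccc3)c3CCC(C)(C)Oc23)c(O)c1 | intermediate (key-step precursor)
14 | methyl 2-[5,7-bis(benzyloxy)-2,2-dimethylchroman-8-yl]-6-methoxy-1-benzofuran-3-carboxylate | COC(=O)c1c(-c2c(OCc3ccccc3)cc(OCc3ccccc3)c3CCC(C)(C)Oc23)oc2cc(OC)ccc12 | intermediate (key-step product)
15 | methyl 2-(5,7-dihydroxy-2,2-dimethylchroman-8-yl)-6-methoxy-1-benzofuran-3-carboxylate | COC(=O)c1c(-c2c(O)cc(O)c3CCC(C)(C)Oc23)oc2cc(OC)ccc12 | intermediate (not isolated)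
16 | 3-hydroxy-9-methoxycoumestan carrying ring E (dimethyldihydropyran, O on C1, CH2 on C2) | COc1ccc2c(c1)oc1c2C(=O)Oc2cc(O)c3CCC(C)(C)Oc3c21 | intermediate
17 | 9-methoxy-3-[(triisopropylsilyl)oxy]coumestan carrying ring E | COc1ccc2c(c1)oc1c2C(=O)Oc2cc(O[Si](C(C)C)(C(C)C)C(C)C)c3CCC(C)(C)Oc3c21 | intermediate
18 | {2-[7-hydroxy-2,2-dimethyl-5-(triisopropylsilyloxy)chroman-8-yl]-6-methoxy-1-benzofuran-3-yl}methanol | COc1ccc2c(CO)c(-c3c(O)cc(O[Si](C(C)C)(C(C)C)C(C)C)c4CCC(C)(C)Oc34)oc2c1 | intermediate
19 | 9-methoxy-3-[(triisopropylsilyl)oxy]-6H-benzofuro[3,2-c]chromene (pterocarp-6a(11a)-ene) carrying ring E | COc1ccc2c(c1)oc1c2COc2cc(O[Si](C(C)C)(C(C)C)C(C)C)c3CCC(C)(C)Oc3c21 | intermediate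
20 | (6aS,11aS)-9-methoxy-3-[(triisopropylsilyl)oxy]pterocarpan carrying ring E (cis ring fusion) | COc1ccc2c(c1)O[C@@H]1c3c(cc(O[Si](C(C)C)(C(C)C)C(C)C)c4c3OC(C)(C)CC4)OC[C@H]21 | intermediate
21 | (6aS,11aS)-3-hydroxy-9-methoxypterocarpan carrying ring E (CNP0207547.1) | COc1ccc2c(c1)O[C@@H]1c3c(cc(O)c4c3OC(C)(C)CC4)OC[C@H]21 | target

**Step count**

Total steps: 15. Longest linear sequence: 14 (steps 1–5 and 7–15, from 1 to 21); step 6 is the one-step side branch.

**Steps most likely to fail and fallbacks**

Step 14 (the step that carries the new-method label). The tetrasubstituted C6a=C11a bond is flanked by ring A with its ring E oxygen at C1, so the ruthenium carbene catalyst may fail to bind it and give no turnover, or may bind it with poor facial discrimination. The fallback uses known chemistry and sets out from 19. Heterogeneous syn-hydrogenation (H2, Pd/C, EtOAc, rt, stopped after one equivalent of hydrogen to limit hydrogenolysis of the C11a–O11 bond) should give the racemic cis-pterocarpan silyl ether F1. Preparative HPLC on a polysaccharide carbamate chiral stationary phase then separates 20 from the (6aR,11aR)-enantiomer F2, which is discarded. The route is rejoined at 20.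

Step 9. Protonolysis of the benzofuran-3-yl–palladium bond may outrun CO insertion, leading to plain cycloisomerisation without C6, or the alkyne, hindered by two ortho oxygens on ring A, may coordinate slowly. The fallback sets out from 13 and separates ring closure from carbonylation. Iodocyclisation (I2, NaHCO3, MeCN, rt; 5-endo-dig iodo-etherification) should give 5,7-bis(benzyloxy)-8-(3-iodo-6-methoxy-1-benzofuran-2-yl)-2,2-dimethylchromane F3. Palladium-catalysed methoxycarbonylation of the aryl iodide (Pd(OAc)2, Xantphos, CO, Et3N, MeOH–DMF, 70 °C) then installs C6 from CO through oxidative addition to zerovalent palladium, a pathway in which no protonolysis competes in the same way. The route is rejoined at 14.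

Step 2. The ambident phenoxide may alkylate on oxygen instead of carbon, or twice on carbon, so that little mono-C-prenyl material is obtained. The fallback sets out from 2 and builds ring E by a different bond-forming sequence. Condensation with 3-methylbut-2-enal (pyridine, 110 °C; Knoevenagel-type C-alkylation, dehydration to the ortho-quinone methide and oxa-6π electrocyclisation, possible only through O2 because O4 is silylated) should give 7-hydroxy-2,2-dimethyl-5-[(triisopropylsilyl)oxy]-2H-chromene-8-carbaldehyde F4. Hydrogenation of its C3=C4 bond (H2, Pd/C, EtOAc, rt) then gives 5, where the route is rejoined; steps 2 and 3 are replaced.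

**Further compounds**

F1 | step 14 | racemic cis-9-methoxy-3-[(triisopropylsilyl)oxy]pterocarpan carrying ring E (both enantiomers) | COc1ccc2c(c1)O[C@@H]1c3c(cc(O[Si](C(C)C)(C(C)C)C(C)C)c4c3OC(C)(C)CC4)OC[C@H]21.COc1ccc2c(c1)O[C@H]1c3c(cc(O[Si](C(C)C)(C(C)C)C(C)C)c4c3OC(C)(C)CC4)OC[C@@H]21
F2 | step 14 | (6aR,11aR)-9-methoxy-3-[(triisopropylsilyl)oxy]pterocarpan carrying ring E | COc1ccc2c(c1)O[C@H]1c3c(cc(O[Si](C(C)C)(C(C)C)C(C)C)c4c3OC(C)(C)CC4)OC[C@@H]21
F3 | step 9 | 5,7-bis(benzyloxy)-8-(3-iodo-6-methoxy-1-benzofuran-2-yl)-2,2-dimethylchromane | COc1ccc2c(I)c(-c3c(OCc4ccccc4)cc(OCc4ccccc4)c4CCC(C)(C)Oc34)oc2c1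
F4 | step 2 | 7-hydroxy-2,2-dimethyl-5-[(triisopropylsilyl)oxy]-2H-chromene-8-carbaldehyde | O=Cc1c(O)cc(O[Si](C(C)C)(C(C)C)C(C)C)c2C=CC(C)(C)Oc12
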